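**Target:** 2-[3,4-dihydroxy-2-(3-methylbut-2-enyl)phenyl]-3,5,7-trihydroxychromen-4-one (2'-prenylquercetin), compound 20. The route has 9 steps, and the ring-forming condensation of phloroglucinol 16 with keto ester 15 is step 8.

## Analysis of the target

The target is a flavonol: a 3,5,7-trihydroxychromen-4-one (benzo ring A, pyranone ring C) that carries at C2 a 3,4-dihydroxyphenyl ring B with a 3-methylbut-2-enyl (prenyl) group at C2'. It has no stereocentre and no configured double bond, so every selectivity question is one of regio- or chemoselectivity. The prenyl alkene sits ortho to the C3' hydroxyl. Acid therefore closes it to a 2,2-dimethylchroman, electrophilic oxidants (peracids, dioxiranes, halogens) attack it, and hydrogenation saturates it. The catechol and the 3-hydroxypyranone are oxidised by air once they are deprotonated.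

Three things make the synthesis hard. Ring B is 1,2,3,4-tetrasubstituted, with the prenyl group wedged between C1' and the C3' oxygen. The C3 oxygen cannot be brought in late by epoxidation of a flavone or chalcone without touching the alkene. Five hydroxyls must be set free at the end without acid, hydrogen or strong base.

The strategy rests on two features. Ring A is the threefold-symmetric 1,3,5-trioxygenated benzene. Ring C adds to it exactly three carbons (C4, the oxygen-bearing C3, and C2 with ring B), which is the chain of an alpha-oxygenated aroylacetic ester. Cutting O1–C2 and C4–C4a therefore leads to phloroglucinol 16 and keto ester 15, in which the C3 oxygen is already at the right oxidation level.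

## Retrosynthetic reasoning

**20 to 19.** The last operation is cleavage of three O–Si bonds. Silyl ethers are chosen for the C3, C3' and C4' oxygens because they can be removed together under buffered, nearly neutral conditions that leave the prenyl alkene and the oxidation-prone polyphenol alone. The C5 and C7 hydroxyls need no protection because they come from ring A unprotected.

**19 to 15 and 16.** Ring C is cut at O1–C2 and C4–C4a. This is the only pair of bonds whose cleavage returns ring A as the symmetric, purchasable 16, so no regiochemistry arises on ring A. It also keeps C2, C3 and C4 together in one fragment, 15, with the C3 oxygen in place. No oxidation is then needed after the alkene is present. In the forward direction the ester carbon of 15 must acylate a ring carbon of 16 (through ketene 17 to diketone 18), and a flanking hydroxyl must then condense with the aryl ketone. Attack at the ketone first would give a coumarin, so the step is run without acid.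

**15 to 10 and 12.** The bond between the ketone carbon and the alpha-carbon is cut as a crossed Claisen condensation. The acid 10 is activated as acyl imidazolide 13 and meets the lithium enolate 14 of the silylated glycolate 12, which is one step from 11. The ring B carbonyl cannot enolise, so only one enolate is possible. The stereocentre this creates is of no consequence because it becomes C3 of the chromone.

**10 to 8.** The aryl–carboxyl bond is cut. Bromine–lithium exchange on 8 gives aryllithium 9, which is carboxylated. In 9 the carbon–lithium bond has no silyloxy group ortho to it, so oxygen-to-carbon silyl migration is not available.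

**8 to 7 to 6.** The two silyl ethers are traced back to the two acetal ethers of 6 by way of catechol 7. The exchange is needed because each protecting group serves only one stage. The acetal ethers direct the metalation that places the prenyl group, but would act as formaldehyde donors towards 16 in the melt. Silyl ethers tolerate the melt, but would not survive as ortho-lithiated species. The exchange is placed at the bromide stage, where no carboxyl group is present and the material is still cheap.

**6 to 2 and 3.** The aryl–CH2 bond is cut. The carbon between the bromine and the neighbouring acetal ether of 2 carries the most acidic ring hydrogen. A lithium amide removes it to give 4, without touching the bromine. Transmetalation to copper (5) then lets the primary carbon of 3 be attacked, giving the linear prenyl group exactly where ring B needs it.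

**2 to 1.** Both phenols of 1 are protected. The bromine of 1 already marks the future C1', para to one oxygen and meta to the other, which is the pattern of ring B.

## Alternatives that were turned down

**Alternative 1:** biomimetic folding of a polyketide.
- **Disconnection:** ring A is opened at C4a–C8a. This leads back to pyrone A1, a masked cinnamoyl triketo ester.
- **Forward key step:** a magnesium alkoxide in its parent alcohol opens the lactone of A1. The carbanion at the future C4a of the chelated triketo ester then attacks the ester carbonyl, and aromatisation gives chalcone A2.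
- **For:** it follows the biosynthetic logic and runs near room temperature. On thermal stress to the prenyl group and the protecting groups it is clearly stronger than the chosen route.
- **Against:** A2 is only a chalcone. Ring C must still be closed and the C3 oxygen introduced. The usual oxidative cyclisation with alkaline peroxide tends towards aurones when the ring A position next to the carbonyl is oxygenated, and epoxidising reagents attack the prenyl alkene. The chain of A1 needs several enolate acylations to build a ring that can be bought. The folding can also take the aldol course or re-close to a pyrone. The acetal ethers of A2 must finally be removed by acid next to the prenyl group with the C3' hydroxyl free.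
- **Comparison:** the chosen strategy buys ring A as 16 and carries the C3 oxygen in from 11. It avoids the late oxidation altogether and is several steps shorter. What it gives up is the mildness of the ring-forming step.

**Alternative 2:** ring B by cycloaddition.
- **Disconnection:** ring B is cut at C2'–C3' and C6'–C1'. This gives ynoate A3 and 3-methoxyfuran A4.
- **Forward key step:** a [4+2] cycloaddition joins the nucleophilic C2 of A4 to the beta-carbon of A3. The oxygen bridge of the adduct then opens towards the methoxy-stabilised cation and the ring aromatises to phenol A5.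
- **For:** the 1,2,3,4 pattern is set in one step by the polarisation of both partners. No ortho-bromoaryllithium is needed, so it is stronger than step 2 of the chosen route on the risk of aryne formation.
- **Against:** it constructs the ring that is easiest to obtain; 6 is two steps from 1. A3 is a singly activated alkyne with a doubly activated CH2 between alkyne and alkene, prone to isomerise. Furan cycloadditions of this kind are reversible and need heat or a Lewis acid. The bridge opening exposes a free phenol beside the prenyl group to acid. A5 carries the C4' oxygen as a methyl ether, whose cleavage needs reagents the alkene does not tolerate. A5 corresponds only to acid 10, so all of ring C remains to be made.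
- **Comparison:** it lengthens the synthesis by three to four steps and solves nothing about the chromone. The chosen route reaches 10 in five steps and puts the risk into the step that builds ring C.

**Alternative 3:** aryne insertion.
- **Disconnection:** O1–C8a, C4–C4a and O1–C2 are cut. Ring A comes from silylaryl triflate A7 and the three carbons of ring C from propiolic acid A6.
- **Forward key step:** a fluoride source releases the benzyne from A7. The carboxylate of A6 adds at the aryne carbon remote from the neighbouring alkoxy group. The aryl anion then takes the acyl group (net insertion into the carboxyl C–O bond), and the resulting phenoxide adds to the alkyne to give flavone A8.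
- **For:** the conditions are mild and the coupling is convergent. The alkoxy group steers the acyl group to C4a next to C5. On temperature it is stronger than the chosen key step.
- **Against:** A8 has no oxygen at C3. Putting it there needs a dioxirane, which attacks the prenyl alkene, or a metalation–oxidation sequence of one to two steps. The aryne can undergo an ene reaction with the trisubstituted alkene of A6. The phenoxide can close in the 5-exo mode to an aurone. Four acetal ethers must be removed by acid with the C3' hydroxyl free beside the prenyl group. A7 needs four to five steps from 16 and A6 two to three from 6.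
- **Comparison:** the chosen strategy uses 16 itself as ring A, has the C3 oxygen in place from the start and ends with a fluoride deprotection. It is shorter by at least three steps, at the price of one hot step.

Key step: step 8

Assumption: phloroglucinol 16 is used in its anhydrous form (the dihydrate is dried before use), since water at the temperature of step 8 would cleave ester and silyl groups. LDA is used as a titrated commercial solution.

## Route

**Step 1**
Reactants: 1 4-bromobenzene-1,2-diol
Product: 2 4-bromo-1,2-bis(methoxymethoxy)benzene
Conditions: MOMCl (2.5 equiv), iPr2NEt (3 equiv), CH2Cl2, 0 °C → rt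
Reagents that add atoms: chloromethyl methyl ether (MOMCl), COCCl
Why: O-alkylation of both phenols by the reactive alpha-chloro ether under amine base; the acetal ethers are the directing groups for step 2.

**Step 2**
Reactants: 2 4-bromo-1,2-bis(methoxymethoxy)benzene; 3 1-bromo-3-methylbut-2-ene
Product: 6 1-bromo-3,4-bis(methoxymethoxy)-2-(3-methylbut-2-enyl)benzene, via aryllithium 4 (not isolated), via arylcopper 5 (not isolated)
Conditions: LDA (1.1 equiv), THF, −78 °C; CuBr·SMe2 (1.1 equiv), −78 °C; 3 (1.3 equiv), −78 → 0 °C
Reagents that add atoms: none
Why: Directed ortho metalation: the amide base removes the ring hydrogen flanked by bromine and an acetal ether and does not exchange the bromine, and at −78 °C 4 should not lose LiBr. Transmetalation to copper followed by allylic substitution at the primary carbon of 3 should give the linear prenyl group.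

**Step 3**
Reactants: 6 1-bromo-3,4-bis(methoxymethoxy)-2-(3-methylbut-2-enyl)benzene
Product: 7 4-bromo-3-(3-methylbut-2-enyl)benzene-1,2-diol
Conditions: conc. aq. HCl (5 equiv), MeOH, 0 °C → rt, argon; NaHCO3 before concentration
Reagents that add atoms: none
Why: Acid-catalysed acetal exchange with the solvent frees both phenols; short exposure at room temperature and neutralisation before concentration should keep the alkene from adding the neighbouring hydroxyl.

**Step 4**
Reactants: 7 4-bromo-3-(3-methylbut-2-enyl)benzene-1,2-diol
Product: 8 4-bromo-1,2-bis(tert-butyldimethylsilyloxy)-3-(3-methylbut-2-enyl)benzene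
Conditions: TBSCl (3 equiv), imidazole (6 equiv), DMF, rt → 40 °C
Reagents that add atoms: tert-butyldimethylsilyl chloride (TBSCl), CC(C)(C)[Si](C)(C)Cl
Why: Imidazole-promoted silylation of both phenols; gentle warming should carry the hindered hydroxyl next to the prenyl group to completion.

**Step 5**
Reactants: 8 4-bromo-1,2-bis(tert-butyldimethylsilyloxy)-3-(3-methylbut-2-enyl)benzene
Product: 10 3,4-bis(tert-butyldimethylsilyloxy)-2-(3-methylbut-2-enyl)benzoic acid, via aryllithium 9 (not isolated)
Conditions: n-BuLi (1.1 equiv), THF, −78 °C, 20 min; CO2 (dry gas), −78 → 0 °C; cold 1 M HCl to pH 3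
Reagents that add atoms: carbon dioxide, O=C=O
Why: Bromine–lithium exchange and carboxylation of the aryllithium; no silyloxy group is ortho to the carbon–lithium bond, so retro-Brook silyl migration is not possible, and the short time at −78 °C should prevent proton transfer from the benzylic-allylic CH2.

**Step 6**
Reactants: 11 methyl glycolate
Product: 12 methyl 2-(tert-butyldimethylsilyloxy)acetate
Conditions: TBSCl (1.1 equiv), imidazole (2 equiv), CH2Cl2, rt
Reagents that add atoms: tert-butyldimethylsilyl chloride (TBSCl), CC(C)(C)[Si](C)(C)Cl
Why: Standard silylation of a primary alcohol.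

**Step 7**
Reactants: 10 3,4-bis(tert-butyldimethylsilyloxy)-2-(3-methylbut-2-enyl)benzoic acid; 12 methyl 2-(tert-butyldimethylsilyloxy)acetate
Product: 15 methyl 3-[3,4-bis(tert-butyldimethylsilyloxy)-2-(3-methylbut-2-enyl)phenyl]-2-(tert-butyldimethylsilyloxy)-3-oxopropanoate (racemic), via acyl imidazolide 13 (not isolated), via lithium enolate 14 (not isolated)
Conditions: 10, CDI (1.1 equiv), THF, rt, 1 h; then added to 14 [12 (3.3 equiv), LDA (3.3 equiv), THF, −78 °C], −78 → −40 °C; aq. NH4Cl
Reagents that add atoms: none
Why: Crossed Claisen condensation of an ester enolate with a non-enolisable acyl imidazolide; the excess of 14 covers the imidazole N–H and the acidic product. The new stereocentre at C2 is formed without control (racemic) and disappears in step 8.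

**Step 8**
Reactants: 15 methyl 3-[3,4-bis(tert-butyldimethylsilyloxy)-2-(3-methylbut-2-enyl)phenyl]-2-(tert-butyldimethylsilyloxy)-3-oxopropanoate; 16 phloroglucinol (benzene-1,3,5-triol)
Product: 19 2-[3,4-bis(tert-butyldimethylsilyloxy)-2-(3-methylbut-2-enyl)phenyl]-3-(tert-butyldimethylsilyloxy)-5,7-dihydroxychromen-4-one, via aroylketene 17 (not isolated), via 1,3-diketone 18 (not isolated)
Conditions: 16 (anhydrous, 3 equiv), neat melt, 240 °C, argon sweep, 10–20 min (microwave or preheated metal bath)
Reagents that add atoms: none
Why: On heating, 15 should lose methanol to the aroyl(silyloxy)ketene 17; direct transesterification to the aryl ester followed by an oxygen-to-carbon acyl shift is the equivalent path. A ring carbon of the very electron-rich 16 attacks the ketene carbon and gives the 2-acylphloroglucinol 18, which forms the C4–C4a bond. A hydroxyl ortho to the new acyl group then adds to the aryl ketone in a 6-exo-trig closure and the adduct loses water, which forms O1–C2 and closes ring C as the 4-pyranone; escape of methanol and water from the melt drives the sequence. The closest known reaction is the Mentzer pyrone synthesis, the uncatalysed thermal condensation of phenols with aroylacetic esters to flavones, in which alpha-substituted esters give 3-substituted flavones. No stereocentre is formed, and the stereocentre of racemic 15 becomes the sp2 carbon C3. The selectivity needed is chromone over coumarin: without acid the arene attacks the ketene or ester carbon and not the ketone, and the ketone of 15 is further shielded by the ortho prenyl group and the alpha-silyloxy group. The threefold symmetry of 16 removes any regiochemical question, and its excess should limit double acylation. With no acid added the prenyl group should persist, and silyl transfer to free phenols is tolerated because step 9 removes all silyl groups.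

**Step 9**
Reactants: 19 2-[3,4-bis(tert-butyldimethylsilyloxy)-2-(3-methylbut-2-enyl)phenyl]-3-(tert-butyldimethylsilyloxy)-5,7-dihydroxychromen-4-one
Product: 20 2-[3,4-dihydroxy-2-(3-methylbut-2-enyl)phenyl]-3,5,7-trihydroxychromen-4-one
Conditions: Bu4NF (4 equiv), AcOH (4 equiv), THF, 0 °C → rt, argon
Reagents that add atoms: none
Why: Fluoride cleaves the two aryl silyl ethers and the enol-type silyl ether at C3; the acetic acid buffer keeps the catechol and the flavonol protonated, which should prevent air oxidation and leaves the prenyl group untouched.

## Compound list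

1 | 4-bromobenzene-1,2-diol | Oc1ccc(Br)cc1O | starting material
2 | 4-bromo-1,2-bis(methoxymethoxy)benzene | COCOc1ccc(Br)cc1OCOC | intermediate
3 | 1-bromo-3-methylbut-2-ene (prenyl bromide) | CC(C)=CCBr | starting material
4 | [6-bromo-2,3-bis(methoxymethoxy)phenyl]lithium | COCOc1ccc(Br)c([Li])c1OCOC | intermediate
5 | [6-bromo-2,3-bis(methoxymethoxy)phenyl]copper | COCOc1ccc(Br)c([Cu])c1OCOC | intermediate
6 | 1-bromo-3,4-bis(methoxymethoxy)-2-(3-methylbut-2-enyl)benzene | CC(C)=CCc1c(Br)ccc(OCOC)c1OCOC | intermediate
7 | 4-bromo-3-(3-methylbut-2-enyl)benzene-1,2-diol | CC(C)=CCc1c(Br)ccc(O)c1O | intermediate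
8 | 4-bromo-1,2-bis(tert-butyldimethylsilyloxy)-3-(3-methylbut-2-enyl)benzene | CC(C)=CCc1c(Br)ccc(O[Si](C)(C)C(C)(C)C)c1O[Si](C)(C)C(C)(C)C | intermediate
9 | [3,4-bis(tert-butyldimethylsilyloxy)-2-(3-methylbut-2-enyl)phenyl]lithium | CC(C)=CCc1c([Li])ccc(O[Si](C)(C)C(C)(C)C)c1O[Si](C)(C)C(C)(C)C | intermediate
10 | 3,4-bis(tert-butyldimethylsilyloxy)-2-(3-methylbut-2-enyl)benzoic acid | CC(C)=CCc1c(C(=O)O)ccc(O[Si](C)(C)C(C)(C)C)c1O[Si](C)(C)C(C)(C)C | intermediate
11 | methyl glycolate | COC(=O)CO | starting material
12 | methyl 2-(tert-butyldimethylsilyloxy)acetate | COC(=O)CO[Si](C)(C)C(C)(C)C | intermediate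
13 | 1-[3,4-bis(tert-butyldimethylsilyloxy)-2-(3-methylbut-2-enyl)benzoyl]imidazole | CC(C)=CCc1c(C(=O)n2ccnc2)ccc(O[Si](C)(C)C(C)(C)C)c1O[Si](C)(C)C(C)(C)C | intermediate
14 | lithium enolate of methyl 2-(tert-butyldimethylsilyloxy)acetate | [Li]OC(OC)=CO[Si](C)(C)C(C)(C)C | intermediate
15 | methyl 3-[3,4-bis(tert-butyldimethylsilyloxy)-2-(3-methylbut-2-enyl)phenyl]-2-(tert-butyldimethylsilyloxy)-3-oxopropanoate (racemic) | CC(C)=CCc1c(C(=O)C(O[Si](C)(C)C(C)(C)C)C(=O)OC)ccc(O[Si](C)(C)C(C)(C)C)c1O[Si](C)(C)C(C)(C)C | intermediate
16 | phloroglucinol (benzene-1,3,5-triol) | Oc1cc(O)cc(O)c1 | starting material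
17 | 3-[3,4-bis(tert-butyldimethylsilyloxy)-2-(3-methylbut-2-enyl)phenyl]-2-(tert-butyldimethylsilyloxy)-3-oxoprop-1-en-1-one (aroylketene) | CC(C)=CCc1c(C(=O)C(O[Si](C)(C)C(C)(C)C)=C=O)ccc(O[Si](C)(C)C(C)(C)C)c1O[Si](C)(C)C(C)(C)C | intermediate
18 | 1-[3,4-bis(tert-butyldimethylsilyloxy)-2-(3-methylbut-2-enyl)phenyl]-2-(tert-butyldimethylsilyloxy)-3-(2,4,6-trihydroxyphenyl)propane-1,3-dione | CC(C)=CCc1c(C(=O)C(O[Si](C)(C)C(C)(C)C)C(=O)c2c(O)cc(O)cc2O)ccc(O[Si](C)(C)C(C)(C)C)c1O[Si](C)(C)C(C)(C)C | intermediate
19 | 2-[3,4-bis(tert-butyldimethylsilyloxy)-2-(3-methylbut-2-enyl)phenyl]-3-(tert-butyldimethylsilyloxy)-5,7-dihydroxychromen-4-one | CC(C)=CCc1c(-c2oc3cc(O)cc(O)c3c(=O)c2O[Si](C)(C)C(C)(C)C)ccc(O[Si](C)(C)C(C)(C)C)c1O[Si](C)(C)C(C)(C)C | intermediate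
20 | 2-[3,4-dihydroxy-2-(3-methylbut-2-enyl)phenyl]-3,5,7-trihydroxychromen-4-one | CC(C)=CCc1c(-c2oc3cc(O)cc(O)c3c(=O)c2O)ccc(O)c1O | target

## Step count and least certain steps

Total step count: 9. Longest linear sequence: 8 steps (steps 1, 2, 3, 4, 5, 7, 8, 9); step 6 is a one-step side branch.

**Step 8 (key step).**
- *What may go wrong:* silyl groups may move from 15 or 19 to the phenols of 16 in the melt, and a C3' hydroxyl freed in this way could close onto the prenyl alkene at this temperature. The ketene 17 may be consumed by dimerisation or by the neighbouring alkene before 16 intercepts it. Lipophilic 15 may mix poorly with molten 16. Attack at the ketone (coumarin mode) is the less likely failure. Loss of a single silyl group without further change is harmless, since such congeners converge on 20 in step 9.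
- *Fallback:* a base-mediated, low-temperature assembly of the same diketone carbon chain, setting out from 16, 12 and 10 and returning at 19.
  - 16 is converted with MOMCl and iPr2NEt into 1,3,5-tris(methoxymethoxy)benzene F1.
  - 12 is converted with N,O-dimethylhydroxylamine hydrochloride and i-PrMgCl into 2-(tert-butyldimethylsilyloxy)-N-methoxy-N-methylacetamide F2.
  - Metalation of F1 with n-BuLi between two acetal ethers and acylation with F2 should give 2-(tert-butyldimethylsilyloxy)-1-[2,4,6-tris(methoxymethoxy)phenyl]ethanone F3.
  - Deprotonation of F3 with LiHMDS (2.2 equiv, THF, −78 °C) and acylation with imidazolide 13 (from 10 and CDI, as in step 7) should give 1-[3,4-bis(tert-butyldimethylsilyloxy)-2-(3-methylbut-2-enyl)phenyl]-2-(tert-butyldimethylsilyloxy)-3-[2,4,6-tris(methoxymethoxy)phenyl]propane-1,3-dione F4.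
  - Brief treatment of F4 with HCl in MeOH at room temperature removes the ring A acetal ethers. The freed ortho hydroxyl condenses with the ring B ketone and water is lost, giving 19 (or congeners lacking one silyl group), which goes on to step 9.
  - Ring B stays silylated during the acid step, so the C3' oxygen cannot add to the alkene.

**Step 2.**
- *What may go wrong:* loss of LiBr from 4 to an aryne if the temperature rises, migration of bromine between lithiated positions, or attack at the tertiary end of 3 to give the branched isomer.
- *Fallback:* metalation without bromine on the ring, setting out from 2 and returning at 10.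
  - Bromine–lithium exchange on 2 (n-BuLi, −78 °C) and carboxylation give 3,4-bis(methoxymethoxy)benzoic acid F5.
  - Its lithium carboxylate and the neighbouring acetal ether together direct s-BuLi/TMEDA (2.2 equiv, THF, −78 °C) to the carbon between them. CuBr·SMe2 and then 3 should give 3,4-bis(methoxymethoxy)-2-(3-methylbut-2-enyl)benzoic acid F6; any prenyl ester is cleaved with LiOH during work-up.
  - HCl in MeOH at room temperature gives 3,4-dihydroxy-2-(3-methylbut-2-enyl)benzoic acid F7.
  - TBSCl and imidazole in DMF give tert-butyldimethylsilyl 3,4-bis(tert-butyldimethylsilyloxy)-2-(3-methylbut-2-enyl)benzoate F8, whose silyl ester alone is hydrolysed by AcOH/THF/water to 10.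

**Step 3.**
- *What may go wrong:* acid-catalysed addition of the freed C2 hydroxyl of 7 to the prenyl alkene (chroman formation) or addition of HCl to the alkene, because the tertiary cation forms easily.
- *Fallback:* the acid step is run on an allyl group and the prenyl group is completed afterwards, setting out from 2 and returning at 8.
  - 2 is metalated as in step 2 (LDA, then CuBr·SMe2) and treated with allyl bromide to give 2-allyl-1-bromo-3,4-bis(methoxymethoxy)benzene F9.
  - HCl in MeOH gives 3-allyl-4-bromobenzene-1,2-diol F10; its terminal alkene can only form a secondary cation and should resist cyclisation.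
  - TBSCl and imidazole give 3-allyl-4-bromo-1,2-bis(tert-butyldimethylsilyloxy)benzene F11.
  - Cross-metathesis of F11 with 2-methylbut-2-ene as solvent and second-generation Grubbs catalyst at 40 °C should give 8.

**Step 7.**
- *What may go wrong:* slow acylation at the hindered carbonyl of 13, self-condensation or silyl migration of enolate 14 on warming, or O-acylation.
- *Fallback:* aldol addition and oxidation in place of the Claisen condensation, setting out from 8 and returning at 15.
  - Bromine–lithium exchange on 8 (n-BuLi, −78 °C) and quenching with DMF give 3,4-bis(tert-butyldimethylsilyloxy)-2-(3-methylbut-2-enyl)benzaldehyde F12.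
  - Addition of enolate 14 (1.2 equiv, −78 °C) gives methyl 3-[3,4-bis(tert-butyldimethylsilyloxy)-2-(3-methylbut-2-enyl)phenyl]-2-(tert-butyldimethylsilyloxy)-3-hydroxypropanoate F13 as a mixture of diastereomers.
  - Oxidation of F13 with Dess–Martin periodinane (NaHCO3, CH2Cl2) gives 15. The aldehyde is a less hindered and more reactive electrophile than 13.

## Further compounds

F1 | step 8 | 1,3,5-tris(methoxymethoxy)benzene | COCOc1cc(OCOC)cc(OCOC)c1
F2 | step 8 | 2-(tert-butyldimethylsilyloxy)-N-methoxy-N-methylacetamide | CON(C)C(=O)CO[Si](C)(C)C(C)(C)C
F3 | step 8 | 2-(tert-butyldimethylsilyloxy)-1-[2,4,6-tris(methoxymethoxy)phenyl]ethanone | COCOc1cc(OCOC)c(C(=O)CO[Si](C)(C)C(C)(C)C)c(OCOC)c1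
F4 | step 8 | 1-[3,4-bis(tert-butyldimethylsilyloxy)-2-(3-methylbut-2-enyl)phenyl]-2-(tert-butyldimethylsilyloxy)-3-[2,4,6-tris(methoxymethoxy)phenyl]propane-1,3-dione | CC(C)=CCc1c(C(=O)C(O[Si](C)(C)C(C)(C)C)C(=O)c2c(OCOC)cc(OCOC)cc2OCOC)ccc(O[Si](C)(C)C(C)(C)C)c1O[Si](C)(C)C(C)(C)C
F5 | step 2 | 3,4-bis(methoxymethoxy)benzoic acid | COCOc1ccc(C(=O)O)cc1OCOC
F6 | step 2 | 3,4-bis(methoxymethoxy)-2-(3-methylbut-2-enyl)benzoic acid | CC(C)=CCc1c(C(=O)O)ccc(OCOC)c1OCOC
F7 | step 2 | 3,4-dihydroxy-2-(3-methylbut-2-enyl)benzoic acid | CC(C)=CCc1c(C(=O)O)ccc(O)c1O
F8 | step 2 | tert-butyldimethylsilyl 3,4-bis(tert-butyldimethylsilyloxy)-2-(3-methylbut-2-enyl)benzoate | CC(C)=CCc1c(C(=O)O[Si](C)(C)C(C)(C)C)ccc(O[Si](C)(C)C(C)(C)C)c1O[Si](C)(C)C(C)(C)C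
F9 | step 3 | 2-allyl-1-bromo-3,4-bis(methoxymethoxy)benzene | C=CCc1c(Br)ccc(OCOC)c1OCOC
F10 | step 3 | 3-allyl-4-bromobenzene-1,2-diol | C=CCc1c(Br)ccc(O)c1O
F11 | step 3 | 3-allyl-4-bromo-1,2-bis(tert-butyldimethylsilyloxy)benzene | C=CCc1c(Br)ccc(O[Si](C)(C)C(C)(C)C)c1O[Si](C)(C)C(C)(C)C
F12 | step 7 | 3,4-bis(tert-butyldimethylsilyloxy)-2-(3-methylbut-2-enyl)benzaldehyde | CC(C)=CCc1c(C=O)ccc(O[Si](C)(C)C(C)(C)C)c1O[Si](C)(C)C(C)(C)C
F13 | step 7 | methyl 3-[3,4-bis(tert-butyldimethylsilyloxy)-2-(3-methylbut-2-enyl)phenyl]-2-(tert-butyldimethylsilyloxy)-3-hydroxypropanoate (mixture of diastereomers) | CC(C)=CCc1c(C(O)C(O[Si](C)(C)C(C)(C)C)C(=O)OC)ccc(O[Si](C)(C)C(C)(C)C)c1O[Si](C)(C)C(C)(C)C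
A1 | alternative 1 | 6-[(E)-4-[3,4-bis(methoxymethoxy)-2-(3-methylbut-2-enyl)phenyl]-2-oxobut-3-enyl]-4-hydroxypyran-2-one | CC(C)=CCc1c(/C=C/C(=O)CC2=CC(O)=CC(=O)O2)ccc(OCOC)c1OCOC
A2 | alternative 1 | (E)-3-[3,4-bis(methoxymethoxy)-2-(3-methylbut-2-enyl)phenyl]-1-(2,4,6-trihydroxyphenyl)prop-2-en-1-one | CC(C)=CCc1c(/C=C/C(=O)c2c(O)cc(O)cc2O)ccc(OCOC)c1OCOC
A3 | alternative 2 | methyl 6-methylhept-5-en-2-ynoate | COC(=O)C#CCC=C(C)C
A4 | alternative 2 | 3-methoxyfuran | COc1ccoc1
A5 | alternative 2 | methyl 3-hydroxy-4-methoxy-2-(3-methylbut-2-enyl)benzoate | COC(=O)c1ccc(OC)c(O)c1CC=C(C)C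
A6 | alternative 3 | 3-[3,4-bis(methoxymethoxy)-2-(3-methylbut-2-enyl)phenyl]prop-2-ynoic acid | CC(C)=CCc1c(C#CC(=O)O)ccc(OCOC)c1OCOC
A7 | alternative 3 | 3,5-bis(methoxymethoxy)-2-(trimethylsilyl)phenyl trifluoromethanesulfonate | COCOc1cc(OCOC)c([Si](C)(C)C)c(OS(=O)(=O)C(F)(F)F)c1
A8 | alternative 3 | 5,7-bis(methoxymethoxy)-2-[3,4-bis(methoxymethoxy)-2-(3-methylbut-2-enyl)phenyl]chromen-4-one | CC(C)=CCc1c(-c2cc(=O)c3c(OCOC)cc(OCOC)cc3o2)ccc(OCOC)c1OCOC
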